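**Retrosynthetic overview**
1. Target 9 ⇒ vinyl oxirane 8 + benzoic anhydride: benzoate opens the oxirane at allylic C5 (SN2) and the C6 alkoxide is benzoylated (two C–O bonds).
2. 8 ⇒ dienyl carbinol 7 by hydroxyl-directed epoxidation of C5=C6 (C–O).
3. 7 ⇒ epoxy enone 4 by Wharton transposition, then a 1,2-acetyl shift that relays the tertiary acetate onto O2.
4. 4 ⇒ prochiral para-quinol diacetate 3 by a desymmetrising catalytic asymmetric epoxidation (key C–O bond; sets all absolute stereochemistry).
5. 3 ⇒ 4-hydroxybenzyl alcohol 1 by acetylation and oxidative dearomatisation. The carbocycle is the original benzene ring; the only rings formed are the C2–C3 oxirane (step 3) and later the C5–C6 oxirane (step 5), and both are opened again.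

Ring numbering in the text: C1 = quaternary carbinol carbon, C2 = CH–OAc, C3=C4 = alkene, C5 and C6 = CH–OBz (C6 next to C1). "Up" is the face of CH2OAc on C1.

Assumption: the quinidine-derived amine is taken to give the enantiomer drawn for 4; if the sense proves opposite, its quinine-derived pseudoenantiomer is used instead.

**Step 1**
Reactants: 1 4-hydroxybenzyl alcohol
Product: 2 4-(acetoxymethyl)phenol
Conditions: immobilized Candida antarctica lipase B (Novozym 435), vinyl acetate (3 equiv), THF, 30 °C
Reagents that add atoms: vinyl acetate, CC(=O)OC=C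
Why: Lipase-catalysed transesterification with an enol ester acylates the aliphatic (benzylic) hydroxyl and not the phenol, and the irreversible acyl donor drives it to completion; no stereocentre is formed.

**Step 2**
Reactants: 2 4-(acetoxymethyl)phenol
Product: 3 [1-(acetyloxy)-4-oxocyclohexa-2,5-dien-1-yl]methyl acetate
Conditions: PhI(OAc)2 (1.1 equiv), AcOH, 15 °C to rt
Reagents that add atoms: (diacetoxyiodo)benzene, CC(=O)OI(OC(C)=O)c1ccccc1
Why: Oxidative dearomatisation of a para-substituted phenol by the trivalent iodine reagent (aryloxy-iodane, then para attack of acetate) gives the para-quinol acetate, a C–O bond formation that creates the quaternary carbinol carbon while the molecule stays mirror-symmetric.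

**Step 3**
Reactants: 3 [1-(acetyloxy)-4-oxocyclohexa-2,5-dien-1-yl]methyl acetate
Product: 4 [(1R,5R,6S)-5-(acetyloxy)-2-oxo-7-oxabicyclo[4.1.0]hept-3-en-5-yl]methyl acetate (oxirane on C2–C3, trans to the C1 acetoxy group)
Conditions: 9-amino-9-deoxy-epi-quinidine (10 mol%), CF3CO2H (20 mol%), 50% aq. H2O2 (1.2 equiv), 1,4-dioxane, 30 °C
Reagents that add atoms: hydrogen peroxide, OO
Why: Proposed new method: a desymmetrising Weitz–Scheffer-type epoxidation under iminium catalysis, in which the primary amine condenses with the dienone carbonyl and the protonated quinuclidine delivers H2O2 to one Re/Si face of a β-carbon; because attack should also come anti to the C1–OAc bond (no hydrogen-bond donor, Felkin-type σ*C–O alignment, lone-pair repulsion), only one of the two enantiotopic enone arms satisfies both demands, so a single C–O bond formation fixes C1, C2 and C3; over-epoxidation is matched only for the minor enantiomer and should raise the ee; the closest known reaction is the cinchona primary amine salt/H2O2 epoxidation of simple 2-cyclohexenones, which has not been used to desymmetrise 4,4-disubstituted cyclohexa-2,5-dienones.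

**Step 4**
Reactants: 4 [(1R,5R,6S)-5-(acetyloxy)-2-oxo-7-oxabicyclo[4.1.0]hept-3-en-5-yl]methyl acetate
Product: 7 [(1R,6S)-6-(acetyloxy)-1-hydroxycyclohexa-2,4-dien-1-yl]methyl acetate, via hydrazone 5 (not isolated), via tertiary-acetate dienol 6 (not isolated)
Conditions: N2H4·H2O (2 equiv), AcOH (0.3 equiv), MeOH, 0 °C to rt; concentrate; then 1,8-diazabicyclo[5.4.0]undec-7-ene (5 mol%), CH2Cl2, 0 °C
Reagents that add atoms: none
Why: Wharton transposition (hydrazone, then alkenyl diazene with oxirane opening and loss of N2) turns C4=O into the C3=C4 alkene and leaves the C2–O bond untouched (OH up, trans to O1), giving the conjugated diene without passing through a dimerising 2,4-dienone; base then drives the trans-1,2 acetyl shift from the tertiary to the secondary oxygen (less hindered ester), which frees the tertiary hydroxyl.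

**Step 5**
Reactants: 7 [(1R,6S)-6-(acetyloxy)-1-hydroxycyclohexa-2,4-dien-1-yl]methyl acetate
Product: 8 [(1S,2R,3S,6S)-3-(acetyloxy)-2-hydroxy-7-oxabicyclo[4.1.0]hept-4-en-2-yl]methyl acetate (oxirane on C5–C6, cis to the tertiary OH)
Conditions: VO(acac)2 (5 mol%), t-BuOOH (1.3 equiv, decane solution), CH2Cl2, 0 °C
Reagents that add atoms: tert-butyl hydroperoxide, CC(C)(C)OO
Why: Hydroxyl-directed vanadium-catalysed epoxidation (Sharpless–Michaelson type): the tertiary allylic alkoxide binds the vanadium tert-butylperoxide and delivers oxygen to the adjacent C5=C6 bond on its own face, while the distal C3=C4 bond (only homoallylic and deactivated by the allylic acetate) is left alone, so both oxirane carbons are set cis to the tertiary OH.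

**Step 6**
Reactants: 8 [(1S,2R,3S,6S)-3-(acetyloxy)-2-hydroxy-7-oxabicyclo[4.1.0]hept-4-en-2-yl]methyl acetate
Product: 9 [(1R,2S,5R,6S)-2-(acetyloxy)-5,6-bis(benzoyloxy)-1-hydroxycyclohex-3-en-1-yl]methyl acetate
Conditions: Bz2O (1.5 equiv), tetrabutylammonium benzoate (20 mol%), toluene, 60 °C
Reagents that add atoms: benzoic anhydride, O=C(OC(=O)c1ccccc1)c1ccccc1
Why: Carboxylate-catalysed epoxide/anhydride addition: benzoate opens the vinyl oxirane by SN2 at the allylic, non-neopentyl carbon C5 with inversion (OBz up) and the C6 alkoxide (down, cis to the tertiary OH) is acylated by the anhydride, which regenerates benzoate, so the trans-5,6-dibenzoate forms in one operation while the hindered tertiary hydroxyl stays free.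

**Compound list**
1 | 4-hydroxybenzyl alcohol | OCc1ccc(O)cc1 | starting material
2 | 4-(acetoxymethyl)phenol | CC(=O)OCc1ccc(O)cc1 | intermediate
3 | [1-(acetyloxy)-4-oxocyclohexa-2,5-dien-1-yl]methyl acetate | CC(=O)OCC1(OC(C)=O)C=CC(=O)C=C1 | intermediate
4 | [(1R,5R,6S)-5-(acetyloxy)-2-oxo-7-oxabicyclo[4.1.0]hept-3-en-5-yl]methyl acetate | CC(=O)OC[C@@]1(OC(C)=O)[C@H]2O[C@H]2C(=O)C=C1 | intermediate
5 | [(1S,5R,6S)-5-(acetyloxy)-2-hydrazinylidene-7-oxabicyclo[4.1.0]hept-3-en-5-yl]methyl acetate (hydrazone of 4) | CC(=O)OC[C@@]1(OC(C)=O)[C@H]2O[C@H]2C(=NN)C=C1 | intermediate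
6 | [(1R,6S)-1-(acetyloxy)-6-hydroxycyclohexa-2,4-dien-1-yl]methyl acetate | CC(=O)OC[C@@]1(OC(C)=O)[C@@H](O)C=CC=C1 | intermediate
7 | [(1R,6S)-6-(acetyloxy)-1-hydroxycyclohexa-2,4-dien-1-yl]methyl acetate | CC(=O)OC[C@@]1(O)[C@@H](OC(C)=O)C=CC=C1 | intermediate
8 | [(1S,2R,3S,6S)-3-(acetyloxy)-2-hydroxy-7-oxabicyclo[4.1.0]hept-4-en-2-yl]methyl acetate | CC(=O)OC[C@@]1(O)[C@@H](OC(C)=O)C=C[C@@H]2O[C@H]12 | intermediate
9 | [(1R,2S,5R,6S)-2-(acetyloxy)-5,6-bis(benzoyloxy)-1-hydroxycyclohex-3-en-1-yl]methyl acetate | CC(=O)OC[C@@]1(O)[C@@H](OC(C)=O)C=C[C@@H](OC(=O)c2ccccc2)[C@@H]1OC(=O)c1ccccc1 | target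

**Step count and risks**
Total steps: 6. Longest linear sequence: 6 (fully linear from 1).

The three steps most likely to fail:

Step 3 (proposed new desymmetrising epoxidation; risks are low ee, the wrong face relative to OAc, or bis-epoxidation). Fallback with known chemistry, setting out from 3: racemic Weitz–Scheffer epoxidation (t-BuOOH, 1,8-diazabicyclo[5.4.0]undec-7-ene, CH2Cl2) gives 4 together with its enantiomer [(1S,5S,6R)-5-(acetyloxy)-2-oxo-7-oxabicyclo[4.1.0]hept-3-en-5-yl]methyl acetate F1. The hydrazine stage of step 4 on this mixture gives 6 and its enantiomer [(1S,6R)-1-(acetyloxy)-6-hydroxycyclohexa-2,4-dien-1-yl]methyl acetate F2. A lipase kinetic resolution (Burkholderia cepacia lipase, vinyl acetate, MTBE) should acetylate the (R)-carbinol F2, as the Kazlauskas rule predicts for a large quaternary and a medium vinyl substituent, to [(1S,6R)-1,6-bis(acetyloxy)cyclohexa-2,4-dien-1-yl]methyl acetate F3. Unreacted 6 is separated and the route is rejoined at compound 6 (base stage of step 4), at the cost of at most 50% yield.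

Step 4 (hydrazine may cleave or scramble the acetates, and the trans-1,2 acetyl shift may stall). Fallback, setting out from 6 (or the crude Wharton mixture): give up the acetyl relay. Methanolysis of all acetates (K2CO3, MeOH, 0 °C) gives the triol (1R,2S)-1-(hydroxymethyl)cyclohexa-3,5-diene-1,2-diol F4. Selective acetylation of its primary and secondary hydroxyls (Ac2O, pyridine, 0 °C, no acyl-transfer catalyst) leaves the tertiary OH free and returns to the route at compound 7.

Step 5 (the acid-sensitive dienyl carbinol may aromatise or rearrange at the vanadium centre, or the vinyl oxirane may not survive). Fallback, setting out from 7: replace epoxidation/opening by directed dihydroxylation and inversion. Hydrogen-bond-directed dihydroxylation (OsO4, TMEDA, 1 equiv each, CH2Cl2, −78 °C, then aq. NaHSO3) adds both oxygens to C5=C6 cis to the tertiary OH and gives [(1S,2S,5S,6S)-2-(acetyloxy)-1,5,6-trihydroxycyclohex-3-en-1-yl]methyl acetate F5. Mitsunobu reaction (PhCO2H, PPh3, DIAD, THF, 0 °C) inverts only the allylic C5 carbinol to give [(1S,2S,5R,6S)-2-(acetyloxy)-5-(benzoyloxy)-1,6-dihydroxycyclohex-3-en-1-yl]methyl acetate F6. Benzoylation of the C6 hydroxyl (BzCl, pyridine, 0 °C) returns to the route at compound 9, the target.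

**Further compounds**
F1 | step 3 | [(1S,5S,6R)-5-(acetyloxy)-2-oxo-7-oxabicyclo[4.1.0]hept-3-en-5-yl]methyl acetate (enantiomer of 4) | CC(=O)OC[C@]1(OC(C)=O)[C@@H]2O[C@@H]2C(=O)C=C1
F2 | step 3 | [(1S,6R)-1-(acetyloxy)-6-hydroxycyclohexa-2,4-dien-1-yl]methyl acetate (enantiomer of 6) | CC(=O)OC[C@]1(OC(C)=O)[C@H](O)C=CC=C1
F3 | step 3 | [(1S,6R)-1,6-bis(acetyloxy)cyclohexa-2,4-dien-1-yl]methyl acetate | CC(=O)OC[C@]1(OC(C)=O)[C@H](OC(C)=O)C=CC=C1
F4 | step 4 | (1R,2S)-1-(hydroxymethyl)cyclohexa-3,5-diene-1,2-diol | OC[C@@]1(O)[C@@H](O)C=CC=C1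
F5 | step 5 | [(1S,2S,5S,6S)-2-(acetyloxy)-1,5,6-trihydroxycyclohex-3-en-1-yl]methyl acetate | CC(=O)OC[C@@]1(O)[C@@H](OC(C)=O)C=C[C@H](O)[C@@H]1O
F6 | step 5 | [(1S,2S,5R,6S)-2-(acetyloxy)-5-(benzoyloxy)-1,6-dihydroxycyclohex-3-en-1-yl]methyl acetate | CC(=O)OC[C@@]1(O)[C@@H](OC(C)=O)C=C[C@@H](OC(=O)c2ccccc2)[C@@H]1O
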